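**Plan**

Cuts: first the two acetates; then O16–C15 (dihydrofuran), C6–O, O9–C13 (tetrahydrofuran), C9–O and C11–C12, back to a bicyclic 8-en-7-one.
The bicycle is cut at C4–C5 and C10–C9 to an acyclic epoxy diene allylsilane, assembled from geranyl chloride, methyl acetoacetate and Me3SiCH2MgCl.
Forward: chain assembly, rings A and B in one cationic step, ring B oxidation to the enone, C12–C16 chain by allyl–allyl coupling, tetrahydrofuran ring, C6 oxygen, dihydrofuran ring last, then acetylation.
Stereochemistry: C3 and C4 from Sharpless epoxidation of a Z-allylic alcohol; C5, C10 and (at first) C9 from chair–chair folding; C9–O from α-face epoxidation of the enone.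
C13 from a second Sharpless epoxidation, inverted in the ether closure; C8 by equilibration to the equatorial methyl; C6 by α-epoxidation of the Δ6-enol ester and acyloxy shift with inversion.

Key step: step 10

Remarks: labdane numbering is used for all compounds (C19 = CH2O on C4, C17 = carbon on C8, C20 = methyl on C10); TBDPS = tert-butyldiphenylsilyl; α/β as in the steroid convention.
Assumption: in the 7-keto-9α,13-ether the closed spiro ether with the equatorial 8α-methyl is taken to be the thermodynamic form (as the natural substitution pattern suggests), so that C8 can be equilibrated through the enol without loss of the ether.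

**Route**

Step 1
Reactants: 1 geranyl chloride
Product: 2 6,7-epoxygeranyl chloride (racemic)
Conditions: mCPBA (1.0 equiv), NaHCO3, CH2Cl2, 0 °C
Reagents that add atoms: 3-chloroperbenzoic acid (mCPBA), OOC(=O)c1cccc(Cl)c1
Why: The Prilezhaev epoxidation takes the electron-rich 6,7-alkene because the allylic chlorine deactivates the 2,3-alkene, and the racemic epoxide stereocentre is destroyed in step 2.

Step 2
Reactants: 2 6,7-epoxygeranyl chloride
Product: 3 (4E)-6-chloro-4-methylhex-4-enal
Conditions: H5IO6, THF/Et2O, 0 °C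
Reagents that add atoms: none
Why: Periodic acid opens the epoxide to the glycol and cleaves it at once (Malaprade cleavage), so that the former C6 of 1 becomes the aldehyde carbon, its oxygen being the epoxide oxygen, and acetone is lost.

Step 3
Reactants: 3 (4E)-6-chloro-4-methylhex-4-enal; 4 ethyl 2-[bis(2,2,2-trifluoroethoxy)phosphoryl]propanoate
Product: 5 ethyl (2Z,6E)-8-chloro-2,6-dimethylocta-2,6-dienoate
Conditions: KHMDS, 18-crown-6, THF, −78 °C
Reagents that add atoms: none
Why: The Still–Gennari olefination with the bis(trifluoroethyl) phosphonate eliminates fast from the kinetic adduct and gives the Z-trisubstituted enoate, with the ester cis to the chain, which is what later places C19 axial.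

Step 4
Reactants: 5 ethyl (2Z,6E)-8-chloro-2,6-dimethylocta-2,6-dienoate
Product: 6 (2Z,6E)-8-chloro-2,6-dimethylocta-2,6-dien-1-ol
Conditions: DIBAL-H (2.2 equiv), CH2Cl2, −78 °C
Reagents that add atoms: none
Why: DIBAL-H reduces the conjugated ester 1,2 to the allylic alcohol at low temperature without touching the alkene geometry or the allylic chloride.

Step 5
Reactants: 6 (2Z,6E)-8-chloro-2,6-dimethylocta-2,6-dien-1-ol
Product: 7 [(2R,3S)-3-[(3E)-5-chloro-3-methylpent-3-en-1-yl]-2-methyloxiran-2-yl]methanol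
Conditions: Ti(OiPr)4, D-(−)-diethyl tartrate, t-BuOOH, 4 Å MS, CH2Cl2, −20 °C
Reagents that add atoms: tert-butyl hydroperoxide, CC(C)(C)OO
Why: In the Sharpless asymmetric epoxidation the titanium tartrate delivers oxygen to one face of the allylic alcohol only, the D-(−)-tartrate giving the (2R,3S)-epoxide (C4 R and C3 S in labdane numbering), while the Z geometry keeps CH2OH cis to the chain and the remote alkene, which has no hydroxyl, does not react.

Step 6
Reactants: 7 [(2R,3S)-3-[(3E)-5-chloro-3-methylpent-3-en-1-yl]-2-methyloxiran-2-yl]methanol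
Product: 8 TBDPS ether of 7
Conditions: TBDPSCl, imidazole, CH2Cl2, 0 °C
Reagents that add atoms: tert-butyldiphenylsilyl chloride, CC(C)(C)[Si](Cl)(c1ccccc1)c1ccccc1
Why: Silylation of the primary alcohol with the bulky, weakly Lewis basic TBDPS group gives an ether that should survive the Lewis acid of step 10 and everything up to step 27.

Step 7
Reactants: 8 TBDPS ether of 7; 9 methyl acetoacetate
Product: 10 methyl (6E)-9-[(2S,3R)-3-(TBDPS-oxymethyl)-3-methyloxiran-2-yl]-7-methyl-3-oxonon-6-enoate
Conditions: 9, NaH then n-BuLi, THF, 0 °C; then 8, 0 °C → rt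
Reagents that add atoms: none
Why: The dianion of the β-keto ester is alkylated at its terminal carbon by the primary allylic chloride (SN2), which adds C7, C8, C9 and C11, and neither the trisubstituted epoxide nor the silyl ether reacts with this enolate.

Step 8
Reactants: 10 β-keto ester
Product: 11 methyl (2Z,6E)-3-(diethoxyphosphoryloxy)-9-[(2S,3R)-3-(TBDPS-oxymethyl)-3-methyloxiran-2-yl]-7-methylnona-2,6-dienoate
Conditions: NaH, (EtO)2P(O)Cl, Et2O, 0 °C
Reagents that add atoms: diethyl chlorophosphate, CCOP(=O)(Cl)OCC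
Why: O-Phosphorylation of the sodium-chelated enolate of the β-keto ester gives the Z-enol phosphate, with the phosphate cis to the ester.

Step 9
Reactants: 11 Z-enol phosphate; 12 (trimethylsilyl)methylmagnesium chloride
Product: 13 methyl (2Z,6E)-9-[(2S,3R)-3-(TBDPS-oxymethyl)-3-methyloxiran-2-yl]-7-methyl-3-[(trimethylsilyl)methyl]nona-2,6-dienoate
Conditions: Ni(acac)2 (10 mol %), THF, 0 °C → rt
Reagents that add atoms: none
Why: The nickel-catalysed Kumada coupling replaces the phosphate by CH2SiMe3 with retention, so that C11 ends trans to C7 (2Z by the sequence rules), the geometry that puts C11 equatorial in the chair closure of ring B.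

Step 10
Reactants: 13 epoxy diene allylsilane ester
Product: 14 methyl 19-(TBDPS-oxy)-3β-hydroxy-12,13,14,15,16-pentanorlabd-8(17)-en-11-oate (5α-H, 9α-H, 10β-CH3)
Conditions: MeAlCl2 (2.2 equiv), CH2Cl2, −78 °C; then Et3N, aq NaHCO3
Reagents that add atoms: none
Why: MeAlCl2 binds the epoxide oxygen, the C4–O bond ionises at the more substituted carbon as the C5=C10 alkene attacks C4 anti to the leaving oxygen, and the C10 cation so formed is captured at C9 by the allylsilane, whose β-silyl cation at C8 loses the silyl group to leave the 8(17)-alkene. The closest known reaction type is the Lewis acid-promoted epoxy-polyene cyclisation terminated by an allylsilane, including terminators in which the (silylmethyl)alkene is conjugated to an ester. Ring A (C4–C5) closes in the 6-endo mode with respect to both the epoxide and the alkene, and ring B (C10–C9) closes 6-endo onto the allylsilane, each through a chair. C3 keeps the (S) configuration of the epoxide and becomes the equatorial 3β-alcohol, C4 is inverted by the anti attack so that the silyloxymethyl group (cis to the chain on the epoxide) ends axial as C19 with the methyl equatorial, C5 and C10 follow from the E geometry of the C5=C10 alkene in the chair–chair fold (trans fusion), and C9 takes the ester equatorial (β) because C11 is trans to C7 on the C8=C9 alkene. The step needs the second ring closure to outrun proton loss from the C10 cation and needs C11 to stay a spectator: the chain is all carbon up to C11, and C11 is held as the ester because an allylic acyloxy group placed 1,4 to silicon would invite Lewis acid-induced 1,4-elimination to a diene.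

Step 11
Reactants: 14 bicyclic ester
Product: 15 19-(TBDPS-oxy)-12,13,14,15,16-pentanorlabd-8(17)-ene-3β,11-diol
Conditions: LiAlH4, THF, 0 °C
Reagents that add atoms: none
Why: LiAlH4 reduces the methyl ester to the primary alcohol without epimerising C9, the silyl ether and the isolated alkene being inert.

Step 12
Reactants: 15 3β,11-diol
Product: 16 11-acetoxy-19-(TBDPS-oxy)-12,13,14,15,16-pentanorlabd-8(17)-en-3β-ol
Conditions: AcCl (1.05 equiv), 2,4,6-collidine, CH2Cl2, −78 °C
Reagents that add atoms: acetyl chloride, CC(Cl)=O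
Why: Acetyl chloride with collidine at low temperature acylates the primary 11-hydroxyl much faster than the secondary 3β-hydroxyl, which sits next to the quaternary C4.

Step 13
Reactants: 16 11-acetate
Product: 17 11-acetoxy-19-(TBDPS-oxy)-12,13,14,15,16-pentanorlabd-8(17)-ene-3β,7α-diol
Conditions: SeO2 (0.5 equiv), t-BuOOH, CH2Cl2, rt
Reagents that add atoms: tert-butyl hydroperoxide, CC(C)(C)OO (terminal oxidant; the oxygen is relayed by SeO2, O=[Se]=O)
Why: In the Riley oxidation SeO2 adds to the exocyclic alkene in an ene reaction and the 2,3-sigmatropic shift returns oxygen to the ring methylene C7 (a CH2 is preferred over the methine C9), on the axial α face as is usual for 8(17)-ene decalins, a centre that is removed in step 14.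

Step 14
Reactants: 17 7α-alcohol
Product: 18 11-acetoxy-3β-hydroxy-19-(TBDPS-oxy)-12,13,14,15,16-pentanorlabd-8(17)-en-7-one
Conditions: MnO2, CH2Cl2, rt
Reagents that add atoms: none
Why: MnO2 oxidises only the allylic 7-alcohol, so that the unprotected 3β-alcohol is spared.

Step 15
Reactants: 18 exocyclic enone
Product: 19 11-acetoxy-3β-hydroxy-19-(TBDPS-oxy)-12,13,14,15,16-pentanorlabd-8-en-7-one
Conditions: RhCl3·3H2O (5 mol %), EtOH, 75 °C
Reagents that add atoms: none
Why: A rhodium hydride formed in ethanol adds to the exocyclic alkene and β-hydride elimination towards C9 moves the double bond into the ring, the known isomerisation of α-methylene ketones to the more substituted conjugated enone, which also turns the C11 acetate into an allylic acetate.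

Step 16
Reactants: 20 2-methylprop-2-en-1-ol; 21 tributyltin chloride
Product: 22 2-[(tributylstannyl)methyl]prop-2-en-1-ol
Conditions: n-BuLi (2.1 equiv), TMEDA, Et2O, 0 °C → rt; then 21, −78 °C → rt; aq NH4Cl
Reagents that add atoms: none
Why: Allylic lithiation of the lithium alkoxide gives the C,O-dianion, which is stannylated at carbon, the O–Sn bond being hydrolysed on work-up.

Step 17
Reactants: 19 8-en-7-one allylic acetate; 22 2-[(tributylstannyl)methyl]prop-2-en-1-ol
Product: 23 3β,14-dihydroxy-19-(TBDPS-oxy)-15-norlabda-8,13(16)-dien-7-one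
Conditions: Pd2(dba)3 (5 mol %), LiCl, DMF, 50 °C
Reagents that add atoms: none
Why: In this Stille-type allyl–allyl coupling zerovalent palladium ionises the γ-acetoxy enone to a π-allyl complex, the allyl group is transferred from tin and the new bond forms at the unhindered terminus C11 and not at the fully substituted C8, either end of the 2-substituted allyl unit giving the same C11–C12 product.

Step 18
Reactants: 23 side-chain allylic alcohol
Product: 24 (13S)-13,16-epoxy-3β,14-dihydroxy-19-(TBDPS-oxy)-15-norlabd-8-en-7-one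
Conditions: Ti(OiPr)4 (0.2 equiv), L-(+)-diisopropyl tartrate, t-BuOOH, 4 Å MS, CH2Cl2, −20 °C
Reagents that add atoms: tert-butyl hydroperoxide, CC(C)(C)OO
Why: Sharpless asymmetric epoxidation of the 2-substituted allylic alcohol with the L-(+)-tartrate sets C13 as the (S)-epoxide by reagent control (the ring stereocentres are too remote to matter), and the electron-poor enone alkene is inert to the titanium peroxide.

Step 19
Reactants: 24 epoxy alcohol
Product: 25 (13R)-13,16-epoxy-3β-hydroxy-7-oxo-19-(TBDPS-oxy)-15-norlabd-8-en-14-al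
Conditions: TEMPO (10 mol %), PhI(OAc)2, CH2Cl2, rt
Reagents that add atoms: none
Why: The oxoammonium oxidation (TEMPO with PhI(OAc)2) is selective for the primary alcohol over the hindered secondary 3β-alcohol and cannot epimerise the quaternary C13 (now R only because the substituent priorities change).

Step 20
Reactants: 25 epoxy aldehyde; 26 dimethyl (1-diazo-2-oxopropyl)phosphonate
Product: 27 (13S)-13,16-epoxy-3β-hydroxy-19-(TBDPS-oxy)labd-8-en-14-yn-7-one
Conditions: K2CO3, MeOH, 0 °C → rt
Reagents that add atoms: none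
Why: The Ohira–Bestmann variant of the Seyferth–Gilbert homologation turns the aldehyde into the terminal alkyne (C14≡C15) under mild carbonate conditions, the diazophosphonate being set free from 26 by methanolysis, without touching the epoxide or the enone.

Step 21
Reactants: 27 ethynyl epoxide enone
Product: 28 (13S)-8α,9α:13,16-diepoxy-3β-hydroxy-19-(TBDPS-oxy)labd-14-yn-7-one
Conditions: H2O2 (30% aq), NaOH, MeOH, 0 °C → rt
Reagents that add atoms: hydrogen peroxide, OO
Why: In the Weitz–Scheffer epoxidation hydroperoxide adds to the β-carbon C9 from the α face, anti to the axial C10 methyl, and the enolate closes on oxygen, which fixes the C9–O bond α, a reaction type known for tetrasubstituted bicyclic enones.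

Step 22
Reactants: 28 epoxy ketone
Product: 29 (13S)-13,16-epoxy-3β,9α-dihydroxy-19-(TBDPS-oxy)labd-14-yn-7-one (8β-H, 8α-CH3)
Conditions: SmI2 (2.5 equiv), THF/MeOH, −90 °C
Reagents that add atoms: none
Why: SmI2 reduces the ketone to the ketyl, the α C8–O bond breaks and a second electron gives the samarium enolate together with the 9α-alkoxide, protonation then giving the β-hydroxy ketone in which C8 is expected to settle as the equatorial 8α-methyl (it remains epimerisable through the enol and is equilibrated in step 23 if needed), while the propargylic epoxide is not reduced.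

Step 23
Reactants: 29 9α-hydroxy ketone
Product: 30 (13R)-9α,13-epoxy-3β,16-dihydroxy-19-(TBDPS-oxy)labd-14-yn-7-one
Conditions: CSA (10 mol %), CH2Cl2, 0 °C → rt
Reagents that add atoms: none
Why: Under acid catalysis the tertiary 9α-hydroxyl opens the epoxide in the 5-exo-tet mode at the tertiary propargylic carbon C13 with inversion, so that the (13S)-epoxide gives the (13R)-spiro ether and 16-OH is set free, the same acid equilibrating C8 to the equatorial methyl.

Step 24
Reactants: 30 spiro ether alkynol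
Product: 31 (13R)-9α,13-epoxy-19-(TBDPS-oxy)labd-6-en-14-yne-3β,7,16-triyl tris(chloroacetate)
Conditions: LiHMDS (3.1 equiv), THF, −78 °C; then (ClCH2CO)2O, −78 → 0 °C
Reagents that add atoms: chloroacetic anhydride, O=C(CCl)OC(=O)CCl
Why: After the two alkoxides have formed, LiHMDS deprotonates the ketone kinetically at the C6 methylene (not at the C8 methine, so the β-alkoxy group is not expelled), and the enolate oxygen and both alkoxides are acylated by the anhydride to give the Δ6-enol ester.

Step 25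
Reactants: 31 Δ6-enol chloroacetate
Product: 33 (13R)-3β,6β,16-tris(chloroacetoxy)-9α,13-epoxy-19-(TBDPS-oxy)labd-14-yn-7-one, via enol ester epoxide 32 (not isolated)
Conditions: dimethyldioxirane, acetone/CH2Cl2, 0 °C; solvent exchange; toluene, 110 °C
Reagents that add atoms: dimethyldioxirane, CC1(C)OO1
Why: Dimethyldioxirane epoxidises the enol ester from the α face because the β face of C6 is covered by the axial C19 and C20 groups, and on heating the α-acyloxy epoxide undergoes the known 1,2-acyloxy shift in which the ester carbonyl oxygen attacks C6 from the β face as the epoxide opens, so that the acyloxy group arrives at C6 with inversion as the axial 6β-ester and C7 becomes the ketone.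

Step 26
Reactants: 33 tris(chloroacetate)
Product: 34 (13R)-9α,13-epoxy-3β,6β,16-trihydroxy-19-(TBDPS-oxy)labd-14-yn-7-one
Conditions: thiourea, NaHCO3, EtOH/THF, 55 °C
Reagents that add atoms: none
Why: Thiourea is S-alkylated by each chloroacetate and the isothiouronium salt cyclises with release of the alcohol, which removes all three esters under nearly neutral conditions that do not enolise the β-alkoxy ketone or the α-ketol.

Step 27
Reactants: 34 silyl ether triol
Product: 35 (13R)-9α,13-epoxy-3β,6β,16,19-tetrahydroxylabd-14-yn-7-one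
Conditions: HF·pyridine, THF/pyridine, 0 °C → rt
Reagents that add atoms: none
Why: Fluoride cleaves the Si–O bond of the neopentyl TBDPS ether under buffered, weakly acidic conditions that leave the α-ketol, the spiro ether and the alkyne alone.

Step 28
Reactants: 35 tetraol alkyne
Product: 36 (13R)-9α,13:15,16-diepoxy-3β,6β,19-trihydroxylabd-14-en-7-one
Conditions: Mo(CO)6 (0.3 equiv), Et3N, Et2O, hν (350 nm); then 35 added in the dark, rt
Reagents that add atoms: none
Why: In the molybdenum-catalysed alkynol cycloisomerisation the terminal alkyne forms a vinylidene complex, the homopropargylic 16-hydroxyl (the only hydroxyl placed for a five-membered ring) adds to C15 and protodemetalation gives the 2,3-dihydrofuran in a formal 5-endo closure, the triethylamine medium protecting the acid-sensitive enol ether.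

Step 29
Reactants: 36 dihydrofuran triol
Product: 37 (13R)-3β,19-diacetoxy-9α,13:15,16-diepoxy-6β-hydroxylabd-14-en-7-one (CNP0317137.1)
Conditions: Ac2O, pyridine, 0 °C → rt
Reagents that add atoms: acetic anhydride, CC(=O)OC(C)=O
Why: Acetic anhydride in pyridine without DMAP acylates the equatorial 3β-hydroxyl and the primary 19-hydroxyl, whereas the axial 6β-hydroxyl, shielded by C19 and C20 and hydrogen-bonded to the C7 carbonyl, stays free.

**Compound list**

1 | geranyl chloride, (2E)-1-chloro-3,7-dimethylocta-2,6-diene | CC(C)=CCC/C(C)=C/CCl | starting material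
2 | 6,7-epoxygeranyl chloride (racemic at the epoxide) | CC1(C)OC1CC/C(C)=C/CCl | intermediate
3 | (4E)-6-chloro-4-methylhex-4-enal | O=CCC/C(C)=C/CCl | intermediate
4 | ethyl 2-[bis(2,2,2-trifluoroethoxy)phosphoryl]propanoate | CCOC(=O)C(C)P(=O)(OCC(F)(F)F)OCC(F)(F)F | starting material
5 | ethyl (2Z,6E)-8-chloro-2,6-dimethylocta-2,6-dienoate | CCOC(=O)/C(C)=C\CC/C(C)=C/CCl | intermediate
6 | (2Z,6E)-8-chloro-2,6-dimethylocta-2,6-dien-1-ol | OC/C(C)=C\CC/C(C)=C/CCl | intermediate
7 | [(2R,3S)-3-[(3E)-5-chloro-3-methylpent-3-en-1-yl]-2-methyloxiran-2-yl]methanol | OC[C@@]1(C)O[C@H]1CC/C(C)=C/CCl | intermediate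
8 | TBDPS ether of 7 | CC(C)(C)[Si](c1ccccc1)(c1ccccc1)OC[C@@]1(C)O[C@H]1CC/C(C)=C/CCl | intermediate
9 | methyl acetoacetate | COC(=O)CC(C)=O | starting material
10 | methyl (6E)-9-[(2S,3R)-3-(TBDPS-oxymethyl)-3-methyloxiran-2-yl]-7-methyl-3-oxonon-6-enoate | CC(C)(C)[Si](c1ccccc1)(c1ccccc1)OC[C@@]1(C)O[C@H]1CC/C(C)=C/CCC(=O)CC(=O)OC | intermediate
11 | (2Z)-enol diethyl phosphate of 10 | CC(C)(C)[Si](c1ccccc1)(c1ccccc1)OC[C@@]1(C)O[C@H]1CC/C(C)=C/CC/C(OP(=O)(OCC)OCC)=C/C(=O)OC | intermediate
12 | (trimethylsilyl)methylmagnesium chloride | C[Si](C)(C)C[Mg]Cl | starting material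
13 | methyl (2Z,6E)-9-[(2S,3R)-3-(TBDPS-oxymethyl)-3-methyloxiran-2-yl]-7-methyl-3-[(trimethylsilyl)methyl]nona-2,6-dienoate | CC(C)(C)[Si](c1ccccc1)(c1ccccc1)OC[C@@]1(C)O[C@H]1CC/C(C)=C/CC/C(C[Si](C)(C)C)=C/C(=O)OC | intermediate
14 | methyl 19-(TBDPS-oxy)-3β-hydroxy-12,13,14,15,16-pentanorlabd-8(17)-en-11-oate | CC(C)(C)[Si](c1ccccc1)(c1ccccc1)OC[C@@]1(C)[C@@H](O)CC[C@@]2(C)[C@H]1CCC(=C)[C@@H]2C(=O)OC | intermediate
15 | 19-(TBDPS-oxy)-12,13,14,15,16-pentanorlabd-8(17)-ene-3β,11-diol | CC(C)(C)[Si](c1ccccc1)(c1ccccc1)OC[C@@]1(C)[C@@H](O)CC[C@@]2(C)[C@H]1CCC(=C)[C@@H]2CO | intermediate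
16 | 11-acetoxy-19-(TBDPS-oxy)-12,13,14,15,16-pentanorlabd-8(17)-en-3β-ol | CC(C)(C)[Si](c1ccccc1)(c1ccccc1)OC[C@@]1(C)[C@@H](O)CC[C@@]2(C)[C@H]1CCC(=C)[C@@H]2COC(C)=O | intermediate
17 | 11-acetoxy-19-(TBDPS-oxy)-12,13,14,15,16-pentanorlabd-8(17)-ene-3β,7α-diol | CC(C)(C)[Si](c1ccccc1)(c1ccccc1)OC[C@@]1(C)[C@@H](O)CC[C@@]2(C)[C@H]1C[C@@H](O)C(=C)[C@@H]2COC(C)=O | intermediate
18 | 11-acetoxy-3β-hydroxy-19-(TBDPS-oxy)-12,13,14,15,16-pentanorlabd-8(17)-en-7-one | CC(C)(C)[Si](c1ccccc1)(c1ccccc1)OC[C@@]1(C)[C@@H](O)CC[C@@]2(C)[C@H]1CC(=O)C(=C)[C@@H]2COC(C)=O | intermediate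
19 | 11-acetoxy-3β-hydroxy-19-(TBDPS-oxy)-12,13,14,15,16-pentanorlabd-8-en-7-one | CC(C)(C)[Si](c1ccccc1)(c1ccccc1)OC[C@@]1(C)[C@@H](O)CC[C@@]2(C)[C@H]1CC(=O)C(C)=C2COC(C)=O | intermediate
20 | 2-methylprop-2-en-1-ol | CC(=C)CO | starting material
21 | tributyltin chloride | CCCC[Sn](Cl)(CCCC)CCCC | starting material
22 | 2-[(tributylstannyl)methyl]prop-2-en-1-ol | CCCC[Sn](CCCC)(CCCC)CC(=C)CO | intermediate
23 | 3β,14-dihydroxy-19-(TBDPS-oxy)-15-norlabda-8,13(16)-dien-7-one | CC(C)(C)[Si](c1ccccc1)(c1ccccc1)OC[C@@]1(C)[C@@H](O)CC[C@@]2(C)[C@H]1CC(=O)C(C)=C2CCC(=C)CO | intermediate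
24 | (13S)-13,16-epoxy-3β,14-dihydroxy-19-(TBDPS-oxy)-15-norlabd-8-en-7-one | CC(C)(C)[Si](c1ccccc1)(c1ccccc1)OC[C@@]1(C)[C@@H](O)CC[C@@]2(C)[C@H]1CC(=O)C(C)=C2CC[C@]3(CO)CO3 | intermediate
25 | (13R)-13,16-epoxy-3β-hydroxy-7-oxo-19-(TBDPS-oxy)-15-norlabd-8-en-14-al | CC(C)(C)[Si](c1ccccc1)(c1ccccc1)OC[C@@]1(C)[C@@H](O)CC[C@@]2(C)[C@H]1CC(=O)C(C)=C2CC[C@]3(C=O)CO3 | intermediate
26 | dimethyl (1-diazo-2-oxopropyl)phosphonate | COP(=O)(OC)C(=[N+]=[N-])C(C)=O | starting material
27 | (13S)-13,16-epoxy-3β-hydroxy-19-(TBDPS-oxy)labd-8-en-14-yn-7-one | CC(C)(C)[Si](c1ccccc1)(c1ccccc1)OC[C@@]1(C)[C@@H](O)CC[C@@]2(C)[C@H]1CC(=O)C(C)=C2CC[C@]3(C#C)CO3 | intermediate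
28 | (13S)-8α,9α:13,16-diepoxy-3β-hydroxy-19-(TBDPS-oxy)labd-14-yn-7-one | CC(C)(C)[Si](c1ccccc1)(c1ccccc1)OC[C@@]1(C)[C@@H](O)CC[C@@]2(C)[C@H]1CC(=O)[C@@]4(C)O[C@@]24CC[C@]3(C#C)CO3 | intermediate
29 | (13S)-13,16-epoxy-3β,9α-dihydroxy-19-(TBDPS-oxy)labd-14-yn-7-one | CC(C)(C)[Si](c1ccccc1)(c1ccccc1)OC[C@@]1(C)[C@@H](O)CC[C@@]2(C)[C@H]1CC(=O)[C@@H](C)[C@]2(O)CC[C@]3(C#C)CO3 | intermediate
30 | (13R)-9α,13-epoxy-3β,16-dihydroxy-19-(TBDPS-oxy)labd-14-yn-7-one | CC(C)(C)[Si](c1ccccc1)(c1ccccc1)OC[C@@]1(C)[C@@H](O)CC[C@@]2(C)[C@H]1CC(=O)[C@@H](C)[C@]21CC[C@](CO)(C#C)O1 | intermediate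
31 | (13R)-9α,13-epoxy-19-(TBDPS-oxy)labd-6-en-14-yne-3β,7,16-triyl tris(chloroacetate) | CC(C)(C)[Si](c1ccccc1)(c1ccccc1)OC[C@@]1(C)[C@@H](OC(=O)CCl)CC[C@@]2(C)[C@H]1C=C(OC(=O)CCl)[C@@H](C)[C@]21CC[C@](COC(=O)CCl)(C#C)O1 | intermediate
32 | (13R)-6α,7α:9α,13-diepoxy-19-(TBDPS-oxy)labd-14-yne-3β,7β,16-triyl tris(chloroacetate), formed in the flask in step 25 | CC(C)(C)[Si](c1ccccc1)(c1ccccc1)OC[C@@]1(C)[C@@H](OC(=O)CCl)CC[C@@]2(C)[C@H]1[C@H]5O[C@@]5(OC(=O)CCl)[C@@H](C)[C@]21CC[C@](COC(=O)CCl)(C#C)O1 | intermediate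
33 | (13R)-3β,6β,16-tris(chloroacetoxy)-9α,13-epoxy-19-(TBDPS-oxy)labd-14-yn-7-one | CC(C)(C)[Si](c1ccccc1)(c1ccccc1)OC[C@@]1(C)[C@@H](OC(=O)CCl)CC[C@@]2(C)[C@H]1[C@H](OC(=O)CCl)C(=O)[C@@H](C)[C@]21CC[C@](COC(=O)CCl)(C#C)O1 | intermediate
34 | (13R)-9α,13-epoxy-3β,6β,16-trihydroxy-19-(TBDPS-oxy)labd-14-yn-7-one | CC(C)(C)[Si](c1ccccc1)(c1ccccc1)OC[C@@]1(C)[C@@H](O)CC[C@@]2(C)[C@H]1[C@H](O)C(=O)[C@@H](C)[C@]21CC[C@](CO)(C#C)O1 | intermediate
35 | (13R)-9α,13-epoxy-3β,6β,16,19-tetrahydroxylabd-14-yn-7-one | OC[C@@]1(C)[C@@H](O)CC[C@@]2(C)[C@H]1[C@H](O)C(=O)[C@@H](C)[C@]21CC[C@](CO)(C#C)O1 | intermediate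
36 | (13R)-9α,13:15,16-diepoxy-3β,6β,19-trihydroxylabd-14-en-7-one | OC[C@@]1(C)[C@@H](O)CC[C@@]2(C)[C@H]1[C@H](O)C(=O)[C@@H](C)[C@]21CC[C@]2(C=COC2)O1 | intermediate
37 | (13R)-3β,19-diacetoxy-9α,13:15,16-diepoxy-6β-hydroxylabd-14-en-7-one (CNP0317137.1) | CC(=O)OC[C@@]1(C)[C@@H](OC(C)=O)CC[C@@]2(C)[C@H]1[C@H](O)C(=O)[C@@H](C)[C@]21CC[C@]2(C=COC2)O1 | target

**Step count**

Total step count: 29. Longest linear sequence: 28 steps (steps 1–15 and 17–29; step 16 prepares the stannane 22).

**Three steps most likely to fail**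

Step 10 (key step). The cascade may stop after ring A: the Lewis acid also binds the ester, the conjugated allylsilane becomes a poor nucleophile, and proton loss from the C10 cation can overtake the second ring closure. The fallback changes the terminator and sets out from 13. DIBAL-H (CH2Cl2, −78 °C) reduces the ester to the allylsilane alcohol F1, and TBSCl/imidazole gives its silyl ether F2. F2 carries an electron-rich, unconjugated allylsilane whose bulky silyl ether oxygen is neither a good Lewis base nor a good leaving group. MeAlCl2 (CH2Cl2, −78 °C) should then close both rings in the same way to the bicyclic TBS ether F3. PPTS in MeOH removes the primary TBS group in the presence of the TBDPS ether, and the route is rejoined at 15.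

Step 17. Transmetalation from tin to the hindered π-allyl palladium complex may be slow, so that homocoupling of the stannane or loss of regiocontrol between C11 and C8 takes over. The fallback replaces the palladium coupling by a radical chain and sets out from 19. K2CO3 in MeOH (0 °C) cleaves the allylic acetate to the 11-hydroxy enone F4, and an Appel reaction (CBr4, PPh3, CH2Cl2, 0 °C) gives the allylic bromide F5. Keck radical allylation of F5 with 22 (AIBN, benzene, 80 °C) is expected to join the delocalised C11/C8 radical to the stannane through its unhindered terminus C11, which keeps the enone conjugated, with loss of the tin radical. The route is rejoined at 23.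

Step 21. Attack of hydroperoxide at the fully substituted β-carbon C9, next to the quaternary C10, may be too slow, so that base-induced degradation of the enone competes or facial selectivity erodes. The fallback forms the C9–O bond by conjugate addition of the C13 oxygen instead and therefore needs the other epoxide enantiomer. It sets out from 23. Sharpless epoxidation with D-(−)-diisopropyl tartrate gives the (13R)-epoxy alcohol F6, TEMPO/PhI(OAc)2 the epoxy aldehyde F7, and the Ohira–Bestmann reagent 26 (K2CO3, MeOH) the (13R)-ethynyl epoxide F8. Sodium 4-methoxybenzyl oxide (4-methoxybenzyl alcohol, NaH, DMF, 60 °C) opens the epoxide at the primary carbon C16 with retention at C13. The tertiary C13 alkoxide so released is expected to add to C9 of the enone in a 5-exo-trig oxa-Michael reaction under thermodynamic control (9α-O, 8α-methyl), giving the 16-O-(4-methoxybenzyl) spiro ether F9. DDQ (CH2Cl2, pH 7 buffer) frees the 16-hydroxyl, and the route is rejoined at 30.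

**Further compounds**

F1 | step 10 | (2Z,6E)-9-[(2S,3R)-3-(TBDPS-oxymethyl)-3-methyloxiran-2-yl]-7-methyl-3-[(trimethylsilyl)methyl]nona-2,6-dien-1-ol | CC(C)(C)[Si](c1ccccc1)(c1ccccc1)OC[C@@]1(C)O[C@H]1CC/C(C)=C/CC/C(C[Si](C)(C)C)=C/CO
F2 | step 10 | tert-butyldimethylsilyl ether of F1 | CC(C)(C)[Si](c1ccccc1)(c1ccccc1)OC[C@@]1(C)O[C@H]1CC/C(C)=C/CC/C(C[Si](C)(C)C)=C/CO[Si](C)(C)C(C)(C)C
F3 | step 10 | 11-(tert-butyldimethylsilyloxy)-19-(TBDPS-oxy)-12,13,14,15,16-pentanorlabd-8(17)-en-3β-ol | CC(C)(C)[Si](c1ccccc1)(c1ccccc1)OC[C@@]1(C)[C@@H](O)CC[C@@]2(C)[C@H]1CCC(=C)[C@@H]2CO[Si](C)(C)C(C)(C)C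
F4 | step 17 | 3β,11-dihydroxy-19-(TBDPS-oxy)-12,13,14,15,16-pentanorlabd-8-en-7-one | CC(C)(C)[Si](c1ccccc1)(c1ccccc1)OC[C@@]1(C)[C@@H](O)CC[C@@]2(C)[C@H]1CC(=O)C(C)=C2CO
F5 | step 17 | 11-bromo-3β-hydroxy-19-(TBDPS-oxy)-12,13,14,15,16-pentanorlabd-8-en-7-one | CC(C)(C)[Si](c1ccccc1)(c1ccccc1)OC[C@@]1(C)[C@@H](O)CC[C@@]2(C)[C@H]1CC(=O)C(C)=C2CBr
F6 | step 21 | (13R)-13,16-epoxy-3β,14-dihydroxy-19-(TBDPS-oxy)-15-norlabd-8-en-7-one | CC(C)(C)[Si](c1ccccc1)(c1ccccc1)OC[C@@]1(C)[C@@H](O)CC[C@@]2(C)[C@H]1CC(=O)C(C)=C2CC[C@@]3(CO)CO3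
F7 | step 21 | (13S)-13,16-epoxy-3β-hydroxy-7-oxo-19-(TBDPS-oxy)-15-norlabd-8-en-14-al | CC(C)(C)[Si](c1ccccc1)(c1ccccc1)OC[C@@]1(C)[C@@H](O)CC[C@@]2(C)[C@H]1CC(=O)C(C)=C2CC[C@@]3(C=O)CO3
F8 | step 21 | (13R)-13,16-epoxy-3β-hydroxy-19-(TBDPS-oxy)labd-8-en-14-yn-7-one | CC(C)(C)[Si](c1ccccc1)(c1ccccc1)OC[C@@]1(C)[C@@H](O)CC[C@@]2(C)[C@H]1CC(=O)C(C)=C2CC[C@@]3(C#C)CO3
F9 | step 21 | (13R)-9α,13-epoxy-3β-hydroxy-16-(4-methoxybenzyloxy)-19-(TBDPS-oxy)labd-14-yn-7-one | CC(C)(C)[Si](c1ccccc1)(c1ccccc1)OC[C@@]1(C)[C@@H](O)CC[C@@]2(C)[C@H]1CC(=O)[C@@H](C)[C@]21CC[C@](COCc3ccc(OC)cc3)(C#C)O1
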